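**Plan**
- Retrosynthesis: the C3 aroyloxy and isopropyl groups go back to a C3 ketone, C4–OH and H-3a to a C3a=C4 alkene, and the C5=C6–C7=O enone to a C6=C7 enol acetate. The resulting cyclohepta-1,4-diene is then cut at C4–C5 and C8–C8a in one stroke.
- Enabling feature: in the seven-membered ring, C5 is the only sp3 carbon between the C3a/C4 pair and the C6/C7 pair. The ring is therefore the Cope product of a cis-divinylcyclopropane (three-ring C4–C5–C6), and the C3a=C8a alkene of the cyclopentene is one of the two vinyl groups.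
- Forward order: the five-membered ring (C1–C3, C3a, C8a plus the C4 aldehyde carbon) is made first. The seven-membered ring arises in the key step from an alkenylcarbene and 2-acetoxy-3-methylbutadiene. Then follow hydroboration, C3 ketone, isopropyl/aroyl, enone and desilylation.
- Stereochemistry: a CBS reduction sets a temporary C3 carbinol. Its silyl ether steers the key step (C8a) and, with the 8a-methyl, the hydroboration (C3a, C4). After oxidation, isopropyl adds to the C3 ketone anti to the 8a-methyl and sets the final C3.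

Key step: step 6

Assumption (chemistry): locants are those of the hydroazulene core of the target (C3 ester carbon, C3a/C8a ring fusion, C4 carbinol, C7 ketone); in step 1 the bromoalkenyl arm is taken as the large group, so the (R)-oxazaborolidine gives the (S)-carbinol; the sulfonyl hydrazide, Rh2(esp)2 and LaCl3·2LiCl are bought.

**Step 1**
Reactants: 1 2-bromo-3-methylcyclopent-2-en-1-one
Product: 2 (1S)-2-bromo-3-methylcyclopent-2-en-1-ol
Conditions: (R)-Me-CBS (10 mol%), BH3·SMe2, THF, −20 °C
Reagents that add atoms: none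
Why: Corey–Bakshi–Shibata reduction; the α-bromoalkenyl arm acts as the large substituent, so hydride should be delivered to one carbonyl face and set the temporary C3 carbinol as S.

**Step 2**
Reactants: 2 (1S)-2-bromo-3-methylcyclopent-2-en-1-ol
Product: 3 {[(1S)-2-bromo-3-methylcyclopent-2-en-1-yl]oxy}triethylsilane
Conditions: TESCl, imidazole, CH2Cl2, 0 °C to rt
Reagents that add atoms: chlorotriethylsilane, CC[Si](Cl)(CC)CC
Why: Standard silyl ether formation; TES is bulky enough to shield one ring face later and can be removed selectively beside a TBS ether.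

**Step 3**
Reactants: 3 {[(1S)-2-bromo-3-methylcyclopent-2-en-1-yl]oxy}triethylsilane
Product: 5 (5S)-2-methyl-5-(triethylsilyloxy)cyclopent-1-ene-1-carbaldehyde, via alkenyllithium 4 (not isolated)
Conditions: t-BuLi (2.1 equiv), Et2O, −78 °C; DMF, −78 to 0 °C; H2O
Reagents that add atoms: N,N-dimethylformamide, CN(C)C=O
Why: Bromine–lithium exchange followed by formylation with DMF; at −78 °C the alkenyllithium should be trapped before silyl migration, and the stereocentre is not touched.

**Step 4**
Reactants: 5 (5S)-2-methyl-5-(triethylsilyloxy)cyclopent-1-ene-1-carbaldehyde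
Product: 6 (E)-N'-{[(5S)-2-methyl-5-(triethylsilyloxy)cyclopent-1-en-1-yl]methylidene}-2-(trifluoromethyl)benzenesulfonohydrazide
Conditions: 2-(CF3)C6H4SO2NHNH2, MeOH, rt
Reagents that add atoms: 2-(trifluoromethyl)benzenesulfonohydrazide, NNS(=O)(=O)c1ccccc1C(F)(F)F
Why: Hydrazone condensation; the ortho-CF3 sulfonyl group allows Bamford–Stevens release of the diazo compound at low temperature in step 6.

**Step 5**
Reactants: 7 3-methylbut-3-en-2-one
Product: 8 3-methylbuta-1,3-dien-2-yl acetate
Conditions: isopropenyl acetate, TsOH (cat.), Cu(OAc)2 (inhibitor), 95 °C, acetone distilled off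
Reagents that add atoms: isopropenyl acetate, CC(=C)OC(C)=O
Why: Acid-catalysed enol acetylation by acyl exchange; the ketone has a single enolisable side, so only the 2-acetoxydiene can form.

**Step 6**
Reactants: 6 (E)-N-sulfonylhydrazone of aldehyde 5; 8 3-methylbuta-1,3-dien-2-yl acetate
Product: 12 (3S,8aR)-6,8a-dimethyl-3-(triethylsilyloxy)-1,2,3,5,8,8a-hexahydroazulen-7-yl acetate, via sodium hydrazonide 9 (not isolated), via diazoalkene 10 (not isolated), via cis-divinylcyclopropane 11 (not isolated)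
Conditions: NaH, PhCF3, 0 °C to rt; 8 (4 equiv), Rh2(esp)2 (1 mol%), 40 °C; then 100 °C
Reagents that add atoms: none
Why: Salt 9 loses sulfinate to give diazoalkene 10, which Rh(II) converts into an electrophilic alkenylcarbene; this should cyclopropanate the methyl-substituted CH2=C(CH3) end of 8 by [2+1] addition (C4–C5 and C4–C6 bonds) to give 11, and a Cope rearrangement through the boat transition state then cleaves C4–C6 as C8–C8a forms, release of cyclopropane strain paying for the quaternary centre. The closest precedent is the tandem cyclopropanation/Cope formal (4+3) cycloaddition of metal vinylcarbenes with 1,3-dienes, here with an acceptor-free carbene released from an N-sulfonylhydrazone. The seven-membered ring closes by [3,3]-sigmatropic ring expansion of the three-membered ring, not by an endo or exo cyclisation, so both ring alkenes are cis by the boat geometry. C8a is the only stereocentre formed: A(1,3) strain with the ring methyl should keep rhodium on the C3 side, H-3 lies in the carbene plane and the pseudo-axial OTES blocks one face, so the diene adds anti to OTES and the boat delivers C8 to C8a on that same face (C8 trans to O-3). The step needs regioselection between the two 1,1-disubstituted alkenes of 8, which rests on acetoxy being a weaker donor than methyl, and a cis-divinyl arrangement, to which trans material should be funnelled by reversible one-centre epimerisation at 100 °C.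

**Step 7**
Reactants: 12 (3S,8aR)-6,8a-dimethyl-3-(triethylsilyloxy)-1,2,3,5,8,8a-hexahydroazulen-7-yl acetate
Product: 14 (3S,3aS,4S,8aR)-4-hydroxy-6,8a-dimethyl-3-(triethylsilyloxy)-1,2,3,3a,4,5,8,8a-octahydroazulen-7-yl acetate, via alkylborane 13 (not isolated)
Conditions: BH3·THF, THF, 0 °C to rt; Me3NO, 60 °C; aqueous work-up
Reagents that add atoms: trimethylamine N-oxide, C[N+](C)(C)[O-]
Why: Hydroboration–oxidation; syn addition with boron at the less substituted C4 from the face opposite the axial 8a-methyl and the C3 silyloxy group (as in Δ5-steroids) should set H-3a trans to the methyl and O-4 cis to H-3a, and the neutral amine-oxide oxidation goes with retention and spares the tetrasubstituted enol acetate.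

**Step 8**
Reactants: 14 C4 alcohol
Product: 15 (3S,3aR,4S,8aR)-4-(tert-butyldimethylsilyloxy)-6,8a-dimethyl-3-(triethylsilyloxy)-1,2,3,3a,4,5,8,8a-octahydroazulen-7-yl acetate
Conditions: TBSOTf, 2,6-lutidine, CH2Cl2, −78 to 0 °C
Reagents that add atoms: tert-butyldimethylsilyl triflate, CC(C)(C)[Si](C)(C)OS(=O)(=O)C(F)(F)F
Why: Silyl triflate silylation of a hindered secondary alcohol; it masks O-4 for the organometallic and palladium steps and is orthogonal to TES.

**Step 9**
Reactants: 15 bis-silyl ether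
Product: 16 (3S,3aR,4S,8aR)-4-(tert-butyldimethylsilyloxy)-3-hydroxy-6,8a-dimethyl-1,2,3,3a,4,5,8,8a-octahydroazulen-7-yl acetate
Conditions: HF·pyridine, pyridine, THF, 0 °C
Reagents that add atoms: none
Why: Selective cleavage of the more labile triethylsilyl ether under buffered HF; the TBS ether and the enol acetate should survive.

**Step 10**
Reactants: 16 C3 alcohol
Product: 17 (3aS,4S,8aR)-4-(tert-butyldimethylsilyloxy)-6,8a-dimethyl-3-oxo-1,2,3,3a,4,5,8,8a-octahydroazulen-7-yl acetate
Conditions: Dess–Martin periodinane, NaHCO3, CH2Cl2, 0 °C to rt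
Reagents that add atoms: none
Why: Dess–Martin oxidation under buffered neutral conditions, which should avoid epimerisation at C3a and β-elimination of the C4 silyloxy group; the temporary C3 stereocentre is erased after doing its work.

**Step 11**
Reactants: 18 4-hydroxybenzoic acid
Product: 20 4-(tert-butyldimethylsilyloxy)benzoic acid, via bis-silylated acid 19 (not isolated)
Conditions: TBSCl (2.3 equiv), imidazole, DMF, rt; then AcOH/THF/H2O, rt
Reagents that add atoms: tert-butyldimethylsilyl chloride, CC(C)(C)[Si](C)(C)Cl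
Why: Exhaustive silylation followed by selective hydrolysis of the labile silyl ester, leaving the aryl silyl ether.

**Step 12**
Reactants: 20 4-(tert-butyldimethylsilyloxy)benzoic acid
Product: 21 4-(tert-butyldimethylsilyloxy)benzoyl chloride
Conditions: (COCl)2, DMF (cat.), CH2Cl2, 0 °C to rt
Reagents that add atoms: oxalyl chloride, O=C(Cl)C(Cl)=O
Why: Acid chloride formation through the Vilsmeier-type chloroiminium catalyst; the product is used crude.

**Step 13**
Reactants: 17 C3 ketone; 21 4-(tert-butyldimethylsilyloxy)benzoyl chloride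
Product: 23 (3R,3aS,4S,8aR)-7-acetoxy-4-(tert-butyldimethylsilyloxy)-6,8a-dimethyl-3-(propan-2-yl)-1,2,3,3a,4,5,8,8a-octahydroazulen-3-yl 4-(tert-butyldimethylsilyloxy)benzoate, via magnesium alkoxide 22 (not isolated)
Conditions: LaCl3·2LiCl, THF, rt; i-PrMgCl, −40 °C; then 21, DMAP (cat.), −40 °C to rt
Reagents that add atoms: isopropylmagnesium chloride, CC(C)[Mg]Cl
Why: Lanthanide-promoted Grignard 1,2-addition (enolisation and β-hydride reduction suppressed) should occur on the H-3a face, opposite the axial 8a-methyl, setting C3 with isopropyl cis to H-3a and oxygen cis to the methyl; the alkoxide is acylated in situ, which places the ester on the tertiary oxygen while O-4 is masked.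

**Step 14**
Reactants: 23 enol acetate
Product: 24 (3R,3aS,4S,8aR)-4-(tert-butyldimethylsilyloxy)-6,8a-dimethyl-7-oxo-3-(propan-2-yl)-1,2,3,3a,4,7,8,8a-octahydroazulen-3-yl 4-(tert-butyldimethylsilyloxy)benzoate
Conditions: Pd(OAc)2 (10 mol%), dppe (10 mol%), Bu3SnOMe (20 mol%), allyl methyl carbonate, MeCN, 80 °C
Reagents that add atoms: none
Why: Tsuji palladium/tin dehydrogenation of enol acetates; the tin methoxide turns the enol acetate into the C6 enolate regiospecifically and β-hydride elimination towards C5 should give the endocyclic C5=C6 enone without touching a stereocentre.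

**Step 15**
Reactants: 24 bis-TBS enone
Product: 25 (3R,3aS,4S,8aR)-4-hydroxy-6,8a-dimethyl-7-oxo-3-(propan-2-yl)-1,2,3,3a,4,7,8,8a-octahydroazulen-3-yl 4-hydroxybenzoate
Conditions: TBAF, AcOH (1:1), THF, 0 °C to rt
Reagents that add atoms: none
Why: Fluoride desilylation of both silyl ethers, buffered with acetic acid so that no free alkoxide or phenoxide can trigger 1,3-acyl migration from the tertiary oxygen or β-elimination.

**Compound list**
1 | 2-bromo-3-methylcyclopent-2-en-1-one | CC1=C(Br)C(=O)CC1 | starting material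
2 | (1S)-2-bromo-3-methylcyclopent-2-en-1-ol | CC1=C(Br)[C@@H](O)CC1 | intermediate
3 | {[(1S)-2-bromo-3-methylcyclopent-2-en-1-yl]oxy}triethylsilane | CC1=C(Br)[C@@H](O[Si](CC)(CC)CC)CC1 | intermediate
4 | [(5S)-2-methyl-5-(triethylsilyloxy)cyclopent-1-en-1-yl]lithium (formed in situ) | CC1=C([Li])[C@@H](O[Si](CC)(CC)CC)CC1 | intermediate
5 | (5S)-2-methyl-5-(triethylsilyloxy)cyclopent-1-ene-1-carbaldehyde | CC1=C(C=O)[C@@H](O[Si](CC)(CC)CC)CC1 | intermediate
6 | (E)-N'-{[(5S)-2-methyl-5-(triethylsilyloxy)cyclopent-1-en-1-yl]methylidene}-2-(trifluoromethyl)benzenesulfonohydrazide | CC1=C(/C=N/NS(=O)(=O)c2ccccc2C(F)(F)F)[C@@H](O[Si](CC)(CC)CC)CC1 | intermediate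
7 | 3-methylbut-3-en-2-one | CC(=C)C(C)=O | starting material
8 | 3-methylbuta-1,3-dien-2-yl acetate | CC(=C)C(=C)OC(C)=O | intermediate
9 | sodium salt of hydrazone 6 (formed in situ) | CC1=C(/C=N/[N-]S(=O)(=O)c2ccccc2C(F)(F)F)[C@@H](O[Si](CC)(CC)CC)CC1.[Na+] | intermediate
10 | (5S)-1-(diazomethyl)-2-methyl-5-(triethylsilyloxy)cyclopent-1-ene (formed in situ) | CC1=C(C=[N+]=[N-])[C@@H](O[Si](CC)(CC)CC)CC1 | intermediate
11 | 1-{(1S,2S)-1-methyl-2-[(5S)-2-methyl-5-(triethylsilyloxy)cyclopent-1-en-1-yl]cyclopropyl}ethenyl acetate, the two alkenyl groups cis (formed in situ) | CC1=C([C@@H]2C[C@]2(C)C(=C)OC(C)=O)[C@@H](O[Si](CC)(CC)CC)CC1 | intermediate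
12 | (3S,8aR)-6,8a-dimethyl-3-(triethylsilyloxy)-1,2,3,5,8,8a-hexahydroazulen-7-yl acetate | CC1=C(OC(C)=O)C[C@@]2(C)CC[C@H](O[Si](CC)(CC)CC)C2=CC1 | intermediate
13 | C4 alkylborane from 12, boron and H-3a cis, both trans to the 8a-methyl (formed in situ) | CC1=C(OC(C)=O)C[C@@]2(C)CC[C@H](O[Si](CC)(CC)CC)[C@@H]2[C@@H](B)C1 | intermediate
14 | (3S,3aS,4S,8aR)-4-hydroxy-6,8a-dimethyl-3-(triethylsilyloxy)-1,2,3,3a,4,5,8,8a-octahydroazulen-7-yl acetate | CC1=C(OC(C)=O)C[C@@]2(C)CC[C@H](O[Si](CC)(CC)CC)[C@@H]2[C@@H](O)C1 | intermediate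
15 | (3S,3aR,4S,8aR)-4-(tert-butyldimethylsilyloxy)-6,8a-dimethyl-3-(triethylsilyloxy)-1,2,3,3a,4,5,8,8a-octahydroazulen-7-yl acetate | CC1=C(OC(C)=O)C[C@@]2(C)CC[C@H](O[Si](CC)(CC)CC)[C@@H]2[C@@H](O[Si](C)(C)C(C)(C)C)C1 | intermediate
16 | (3S,3aR,4S,8aR)-4-(tert-butyldimethylsilyloxy)-3-hydroxy-6,8a-dimethyl-1,2,3,3a,4,5,8,8a-octahydroazulen-7-yl acetate | CC1=C(OC(C)=O)C[C@@]2(C)CC[C@H](O)[C@@H]2[C@@H](O[Si](C)(C)C(C)(C)C)C1 | intermediate
17 | (3aS,4S,8aR)-4-(tert-butyldimethylsilyloxy)-6,8a-dimethyl-3-oxo-1,2,3,3a,4,5,8,8a-octahydroazulen-7-yl acetate | CC1=C(OC(C)=O)C[C@@]2(C)CCC(=O)[C@@H]2[C@@H](O[Si](C)(C)C(C)(C)C)C1 | intermediate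
18 | 4-hydroxybenzoic acid | OC(=O)c1ccc(O)cc1 | starting material
19 | tert-butyldimethylsilyl 4-(tert-butyldimethylsilyloxy)benzoate (formed in situ) | CC(C)(C)[Si](C)(C)OC(=O)c1ccc(O[Si](C)(C)C(C)(C)C)cc1 | intermediate
20 | 4-(tert-butyldimethylsilyloxy)benzoic acid | OC(=O)c1ccc(O[Si](C)(C)C(C)(C)C)cc1 | intermediate
21 | 4-(tert-butyldimethylsilyloxy)benzoyl chloride | O=C(Cl)c1ccc(O[Si](C)(C)C(C)(C)C)cc1 | intermediate
22 | chloromagnesium (3R,3aS,4S,8aR)-alkoxide from isopropyl addition to 17 (formed in situ) | CC1=C(OC(C)=O)C[C@@]2(C)CC[C@@](O[Mg]Cl)(C(C)C)[C@@H]2[C@@H](O[Si](C)(C)C(C)(C)C)C1 | intermediate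
23 | (3R,3aS,4S,8aR)-7-acetoxy-4-(tert-butyldimethylsilyloxy)-6,8a-dimethyl-3-(propan-2-yl)-1,2,3,3a,4,5,8,8a-octahydroazulen-3-yl 4-(tert-butyldimethylsilyloxy)benzoate | CC1=C(OC(C)=O)C[C@@]2(C)CC[C@@](OC(=O)c3ccc(O[Si](C)(C)C(C)(C)C)cc3)(C(C)C)[C@@H]2[C@@H](O[Si](C)(C)C(C)(C)C)C1 | intermediate
24 | (3R,3aS,4S,8aR)-4-(tert-butyldimethylsilyloxy)-6,8a-dimethyl-7-oxo-3-(propan-2-yl)-1,2,3,3a,4,7,8,8a-octahydroazulen-3-yl 4-(tert-butyldimethylsilyloxy)benzoate | CC1=C[C@H](O[Si](C)(C)C(C)(C)C)[C@@H]2[C@](C)(CC[C@@]2(OC(=O)c2ccc(O[Si](C)(C)C(C)(C)C)cc2)C(C)C)CC1=O | intermediate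
25 | (3R,3aS,4S,8aR)-4-hydroxy-6,8a-dimethyl-7-oxo-3-(propan-2-yl)-1,2,3,3a,4,7,8,8a-octahydroazulen-3-yl 4-hydroxybenzoate (CNP0153637.1) | CC1=C[C@H](O)[C@@H]2[C@](C)(CC[C@@]2(OC(=O)c2ccc(O)cc2)C(C)C)CC1=O | target

**Step count**
Total: 15 steps. Longest linear sequence: 12 steps (1–4, 6–10, 13–15).

**Steps most likely to fail, with fallbacks**

Step 6. The carbene may be consumed on the acetoxy-substituted alkene of the diene, by pyrazole formation or by dimerisation, or the hindered Cope step may stall. The fallback builds the divinylcyclopropane stepwise and sets out from aldehyde 5. Horner–Wadsworth–Emmons reaction with diethyl (3-oxobutan-2-yl)phosphonate (NaH, THF) should give (3E)-3-methyl-4-[(5S)-2-methyl-5-(triethylsilyloxy)cyclopent-1-en-1-yl]but-3-en-2-one F1. Corey–Chaykovsky cyclopropanation with dimethylsulfoxonium methylide (the ylide carbon becomes C5) should give 1-{trans-1-methyl-2-[(5S)-2-methyl-5-(triethylsilyloxy)cyclopent-1-en-1-yl]cyclopropyl}ethan-1-one F2, with the acetyl group trans to the cyclopentenyl group. O-Acetylation of its potassium enolate (KHMDS, then Ac2O, THF, −78 °C) should give the trans-divinylcyclopropane enol acetate F3. Heating F3 in xylene at about 150 °C should epimerise one ring carbon through the bis-allylic diradical to 11, which rearranges to 12, where the route is rejoined. Both cyclopropane diastereomers should converge, because the Cope transition state anti to the silyloxy group selects C8a.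

Step 13. The Grignard reagent may enolise or reduce the ketone with loss of the β-silyloxy group, add from the wrong face, or the hindered tertiary alkoxide may resist acylation. The fallback sets out from ketone 17 and uses an sp2 nucleophile without β-hydrogens. Isopropenylmagnesium bromide with CeCl3 (THF, −78 °C) should give the tertiary alcohol (3S,3aS,4S,8aR)-4-(tert-butyldimethylsilyloxy)-3-hydroxy-6,8a-dimethyl-3-(prop-1-en-2-yl)-1,2,3,3a,4,5,8,8a-octahydroazulen-7-yl acetate F4, which is isolated. Deprotonation with KHMDS and acylation with 21 should give the isopropenyl ester F5. Hydrogenation of the 1,1-disubstituted alkene of F5 with Wilkinson's catalyst, which should leave the tetrasubstituted enol acetate alone, returns to 23.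

Step 14. The palladium enolate may undergo allyl transfer to C6 (Tsuji allylation) or eliminate towards the methyl group instead of C5. The fallback sets out from enol acetate 23 and uses halogenation and elimination. NBS in aqueous THF at 0 °C should give the C6 α-bromo ketone F6 (C6 epimers). Dehydrobromination with Li2CO3 and LiBr in DMF at about 100 °C should give the conjugated endocyclic enone 24, where the route is rejoined.

**Further compounds**
F1 | step 6 | (3E)-3-methyl-4-[(5S)-2-methyl-5-(triethylsilyloxy)cyclopent-1-en-1-yl]but-3-en-2-one | CC1=C(/C=C(\C)C(C)=O)[C@@H](O[Si](CC)(CC)CC)CC1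
F2 | step 6 | 1-{trans-1-methyl-2-[(5S)-2-methyl-5-(triethylsilyloxy)cyclopent-1-en-1-yl]cyclopropyl}ethan-1-one (one of two ring diastereomers shown) | CC1=C([C@@H]2C[C@@]2(C)C(C)=O)[C@@H](O[Si](CC)(CC)CC)CC1
F3 | step 6 | 1-{trans-1-methyl-2-[(5S)-2-methyl-5-(triethylsilyloxy)cyclopent-1-en-1-yl]cyclopropyl}ethenyl acetate (one of two ring diastereomers shown) | CC1=C([C@@H]2C[C@@]2(C)C(=C)OC(C)=O)[C@@H](O[Si](CC)(CC)CC)CC1
F4 | step 13 | (3S,3aS,4S,8aR)-4-(tert-butyldimethylsilyloxy)-3-hydroxy-6,8a-dimethyl-3-(prop-1-en-2-yl)-1,2,3,3a,4,5,8,8a-octahydroazulen-7-yl acetate | CC1=C(OC(C)=O)C[C@@]2(C)CC[C@@](O)(C(C)=C)[C@@H]2[C@@H](O[Si](C)(C)C(C)(C)C)C1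
F5 | step 13 | (3S,3aS,4S,8aR)-7-acetoxy-4-(tert-butyldimethylsilyloxy)-6,8a-dimethyl-3-(prop-1-en-2-yl)-1,2,3,3a,4,5,8,8a-octahydroazulen-3-yl 4-(tert-butyldimethylsilyloxy)benzoate | CC1=C(OC(C)=O)C[C@@]2(C)CC[C@@](OC(=O)c3ccc(O[Si](C)(C)C(C)(C)C)cc3)(C(C)=C)[C@@H]2[C@@H](O[Si](C)(C)C(C)(C)C)C1
F6 | step 14 | (3R,3aS,4S,8aR)-6-bromo-4-(tert-butyldimethylsilyloxy)-6,8a-dimethyl-7-oxo-3-(propan-2-yl)decahydroazulen-3-yl 4-(tert-butyldimethylsilyloxy)benzoate (C6 epimers) | CC1(Br)C[C@H](O[Si](C)(C)C(C)(C)C)[C@@H]2[C@](C)(CC[C@@]2(OC(=O)c2ccc(O[Si](C)(C)C(C)(C)C)cc2)C(C)C)CC1=O
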